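The constants are those of an exercise, and the outcome is calculated.

Beside a neighbour charged with more electrophile, this flask raises one question: how much electrophile can its nucleophile pay for?

electrophile 0.013 M; free base 6.50 mM; solid nucleophile 0.0130 M; time 20 h

    electrophile + nucleophile → acid set free + target (k1 = 0.0992 M⁻¹ s⁻¹)
    nucleophile + acid set free ⇌ protonated nucleophile, settled at all times (K2 = 86000 M⁻¹)
    electrophile + target → side product (k3 = 0.0370 M⁻¹ s⁻¹)
    solid nucleophile ⇌ nucleophile, rate k4*(cs4 - [nucleophile]) while solid is left; crystals form when [nucleophile] > cs4 (cs4 = 8.4 mM, k4 = 0.00444 s⁻¹)
    acid set free + free base ⇌ salt of the base (K5 = 201 M⁻¹, k5 = 0.0408 M⁻¹ s⁻¹)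

- percent here means electrophile units held: one side product counts as two
- solid nucleophile is a solid; its amount is given per volume of the solution
- at the start none of the solid nucleophile is in solution
- run time (flask): 20 h

* part of the electrophile that has reacted at 20 h
* share of free nucleophile in free nucleophile and protonated nucleophile together, at 20 h

Each coupling sets free one acid. The nucleophile binds acid with 86000 M⁻¹, the free base with 201 M⁻¹, and because the base is so much the weaker sink, the reckoning here lets a second nucleophile pay for each coupling. Each target can then take a second electrophile into side product. This flask therefore has a reach of 100 %, the reach being the solid nucleophile charged over the electrophile charged: the share of the electrophile paid for at two nucleophile per coupling and one further electrophile per target.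

The bound from above on the electrophile used is plainly 100 percent. For the bound from below, solve the two ends and join them. The half-life of the nucleophile by coupling, 0.15 h, is shorter than the 20 h available, so the fast end leaves target and electrophile equal at 6.50 mM, with half of the electrophile coupled. In the slow end these equal partners fall to 0.355 mM, which puts the bound at 97.3 %. For the free share, the same end state with the base balanced against the protonated nucleophile gives 6.42 %. Below it the hand stops.

The forecast, 99.4 % and 1.7 %, stands inside this bracket, on the ground that “each coupling uses up a second nucleophile as acid sink”. The flask gives 99.8 % and 1.89 %.

The electrophile used lies at the reach. In this flask half of the coupling turnover was done by 0.204 h and half of the side step's by 1.11 h, and 93.5 % of the electrophile was used at 5.00 h. The salt of the base stood at 7.00 × 10⁻⁴ M at the asked time, and the step forming it makes no difference to the electrophile used.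

The neighbour charged with 0.033 M of electrophile, where the nucleophile is the limiting reagent, has a reach of 39.4 %, and with each nucleophile coupling once its ceiling is twice that, 78.8 %. That flask gives 58.1 %, between the two.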